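Numbering (isochromene): ring A = pyran C1, O2, C3, C4, C4a, C8a. Ring B = carbocycle C4a, C5, C6, C7, C8, C8a. Side chain = C1'–C7'.
Enabling feature: the six atoms of ring B can be read as a diene C6=C7–C8=C8a plus an alkyne C4a≡C5. The four ring A atoms C1–O2–C3–C4 already link C8a to C4a, so they can serve as the ester tether of a dienyl but-3-ynoate.
Retrosynthetic cuts, in order: C8 O–acetyl; C6 ketone back to a silyl ether; C3–C1' (Suzuki–Miyaura coupling on the dienol phosphate of a δ-lactone); the C7/C8 cis-diol back to C7=C8; C4a–C8a and C5–C6 together ([4+2]); O2–C3 (ester).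
Forward: the open chain is assembled in four steps and rings A and B close together in step 5. The diol, the side chain at C3, the C6 ketone and the C8 acetate follow.
Stereochemistry: C8a comes from the chiral diphosphine on rhodium, and C6 (temporary) from the E,E-diene. C7 and C8 come from osmylation on the face opposite C1 and C6–O, and C5' from (S)-2-methylbutan-1-ol. C3'=C4' is Z in the target and comes from a Still–Gennari olefination. C1'=C2' is E and comes from a chromium-mediated boryl olefination.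

Key step: step 5

Assumption: the facial preference of the rhodium–BINAP catalyst on this substrate class cannot be derived from a model. The ligand is therefore defined as the enantiomer that gives the (6R,8aR) series.
Abbreviations: TBS = tert-butyldimethylsilyl, TES = triethylsilyl, Bpin = 4,4,5,5-tetramethyl-1,3,2-dioxaborolan-2-yl, NMO = N-methylmorpholine N-oxide.

Step 1
Reactants: 1 but-3-en-1-yl acetate; 2 methacrolein (2-methylprop-2-enal)
Product: 3 (3E)-4-methyl-5-oxopent-3-en-1-yl acetate
Conditions: second-generation Grubbs catalyst RuCl2(=CHPh)(PCy3)(SIMes) (3 mol %), 2 (4 equiv), CH2Cl2, 40 °C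
Reagents that add atoms: none
Why: Cross metathesis of a terminal alkene with excess methacrolein is a known entry to 2-methyl-2-enals, is driven by loss of ethene and should favour the less crowded E alkene.

Step 2
Reactants: 3 (3E)-4-methyl-5-oxopent-3-en-1-yl acetate
Product: 4 (2E,4E)-5-(TBSO)-4-methylpenta-2,4-dien-1-yl acetate
Conditions: TBSOTf (1.2 equiv), Et3N (2 equiv), CH2Cl2, −78 to 0 °C; Et3N-washed silica
Reagents that add atoms: tert-butyldimethylsilyl triflate CC(C)(C)[Si](C)(C)OS(=O)(=O)C(F)(F)F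
Why: Soft enolisation (O-silylation, then γ-deprotonation by the amine) is the standard route from 2-enals to 1-silyloxydienes, in which the s-trans enal gives the E enol ether and allylic 1,3-strain with the C-methyl group turns CH2OAc outward to give the E alkene.

Step 3
Reactants: 4 (2E,4E)-5-(TBSO)-4-methylpenta-2,4-dien-1-yl acetate
Product: 5 (2E,4E)-5-(TBSO)-4-methylpenta-2,4-dien-1-ol
Conditions: i-Bu2AlH (2.2 equiv), CH2Cl2, −78 °C; aq. potassium sodium tartrate
Reagents that add atoms: none
Why: Reductive ester cleavage at low temperature leaves the silyl dienol ether alone, whereas acid, fluoride or methoxide could cleave it, and the tartrate work-up stays non-acidic.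

Step 4
Reactants: 5 (2E,4E)-5-(TBSO)-4-methylpenta-2,4-dien-1-ol; 6 but-3-ynoic acid
Product: 7 (2E,4E)-5-(TBSO)-4-methylpenta-2,4-dien-1-yl but-3-ynoate
Conditions: DCC (1.2 equiv), 6 (1.2 equiv), CH2Cl2, −10 to 0 °C, no amine additive
Reagents that add atoms: none
Why: Carbodiimide esterification of a primary alcohol is routine, and leaving out amine catalysts avoids the base-induced shift of the but-3-ynoate to the buta-2,3-dienoate.

Step 5
Reactants: 7 (2E,4E)-5-(TBSO)-4-methylpenta-2,4-dien-1-yl but-3-ynoate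
Product: 8 (6R,8aR)-6-(TBSO)-7-methyl-1,4,6,8a-tetrahydro-3H-isochromen-3-one (C1 and OTBS on the same face)
Conditions: [Rh(cod)2]BF4 (10 mol %), BINAP (10 mol %, whichever enantiomer leads to (6R,8aR)-8), H2 (1 atm, pre-activation, then Ar), 2,6-di-tert-butyl-4-methylpyridine (20 mol %), ClCH2CH2Cl, slow addition of 7 to 0.01 M, 25 to 60 °C
Reagents that add atoms: none
Why: Proposed new method: the cationic monovalent rhodium centre, freed from cod, should bind the s-cis diene and the alkyne of 7, couple C4a to C8a by oxidative cyclisation to an η3-allyl rhodacycle, and then join C5 to C6 by reductive elimination, which leaves the C4a=C5 and C7=C8 alkenes of a formal [4+2] adduct. The closest known reaction type is the rhodium-catalysed intramolecular diene–yne [4+2] cycloaddition with three-atom ether, sulfonamide, malonate and propiolate-ester tethers, including enantioselective versions with chiral diphosphines, whereas a four-atom but-3-ynoate tether bearing a 1-silyloxydiene has not been shown. Ring A closes in the oxidative cyclisation (6-exo-dig at the alkyne, 6-exo-trig at the diene terminus), and ring B closes in the reductive elimination from the seven-membered rhodacycle reached by allyl shift. C8a is set by the diphosphine, which decides which diene face sits on the metal, and C6 follows from C8a because addition across the E,E-diene is suprafacial and places the two outer groups (C1 and OTBS) cis. The step needs regiocontrol, which the tether secures because only C8a can reach C4a. It also needs chemoselectivity over alkyne oligomerisation, alkyne-to-allene shift, ionisation of the allylic ester and loss of silanol from 8, which high dilution, the absence of amine base and the hindered pyridine as proton trap are meant to secure.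

Step 6
Reactants: 8 (6R,8aR)-6-(TBSO)-7-methyl-1,4,6,8a-tetrahydro-3H-isochromen-3-one
Product: 9 (6R,7R,8R,8aR)-6-(TBSO)-7,8-dihydroxy-7-methyl-1,4,6,7,8,8a-hexahydro-3H-isochromen-3-one
Conditions: OsO4 (2 mol %), NMO (1.05 equiv), acetone–H2O, 0 °C
Reagents that add atoms: OsO4 O=[Os](=O)(=O)=O (oxygen carrier); N-methylmorpholine N-oxide C[N+]1([O-])CCOCC1; water O
Why: Catalytic osmium tetroxide syn-dihydroxylation should choose C7=C8, which carries a donor methyl group, over C4a=C5, which is flanked by the withdrawing CH2C(=O)O unit at the ring fusion, and attack on the face opposite C1 and the C6 silyloxy group sets C7 and C8 with both oxygens anti to C1.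

Step 7
Reactants: 9 (6R,7R,8R,8aR)-6-(TBSO)-7,8-dihydroxy-7-methyl-1,4,6,7,8,8a-hexahydro-3H-isochromen-3-one
Product: 10 (6R,7S,8R,8aR)-6-(TBSO)-7-methyl-7,8-bis(TESO)-1,4,6,7,8,8a-hexahydro-3H-isochromen-3-one (same spatial arrangement as 9; the C7 descriptor changes by priority only)
Conditions: Et3SiOTf (3 equiv), 2,6-lutidine (5 equiv), CH2Cl2, −78 to 0 °C
Reagents that add atoms: triethylsilyl triflate CC[Si](CC)(CC)OS(=O)(=O)C(F)(F)F
Why: Silyl triflate with 2,6-lutidine silylates secondary and tertiary alcohols alike, the weak hindered base does not enolise the lactone, and all three silyl ethers can later fall in one fluoride step without acid.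

Step 8
Reactants: 10 (6R,7S,8R,8aR)-6-(TBSO)-7-methyl-7,8-bis(TESO)-1,4,6,7,8,8a-hexahydro-3H-isochromen-3-one
Product: 12 diphenyl (6R,7S,8R,8aR)-6-(TBSO)-7-methyl-7,8-bis(TESO)-6,7,8,8a-tetrahydro-1H-isochromen-3-yl phosphate, via potassium dienolate 11 (not isolated)
Conditions: KN(SiMe3)2 (1.2 equiv), THF–DMPU, −78 °C, 10 min; then (PhO)2P(O)Cl (1.5 equiv), −78 °C; Et3N-washed silica
Reagents that add atoms: diphenyl chlorophosphate O=P(Cl)(Oc1ccccc1)Oc1ccccc1; KN(SiMe3)2 C[Si](C)(C)[N-][Si](C)(C)C.[K+] (potassium of 11 only)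
Why: Ketene acetal phosphate formation from lactone enolates is well known, and because the C4 protons are both α to the carbonyl and allylic, kinetic deprotonation of the unconjugated lactone gives the C3=C4–C4a=C5 dienolate without touching C8a–H, while the low temperature holds back loss of the C6 silyloxide.

Step 9
Reactants: 13 (S)-2-methylbutan-1-ol
Product: 14 (S)-2-methylbutanal
Conditions: TEMPO (1 mol %), KBr (10 mol %), NaOCl (1.1 equiv), aq. NaHCO3, CH2Cl2–H2O, 0 °C
Reagents that add atoms: none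
Why: The buffered two-phase nitroxyl/hypochlorite (Anelli) oxidation is the established way to this aldehyde without loss of configuration at the α-carbon.

Step 10
Reactants: 14 (S)-2-methylbutanal; 15 ethyl 2-[bis(2,2,2-trifluoroethoxy)phosphoryl]propanoate
Product: 17 ethyl (2Z,4S)-2,4-dimethylhex-2-enoate, via potassium phosphonate carbanion 16 (not isolated)
Conditions: 15, KN(SiMe3)2, 18-crown-6, THF, −78 °C; then 14, −78 °C
Reagents that add atoms: KN(SiMe3)2 C[Si](C)(C)[N-][Si](C)(C)C.[K+] (potassium of 16 only)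
Why: In the Still–Gennari olefination the electron-poor phosphonate with a dissociated potassium ion eliminates fast from the kinetic adduct, which should give the Z trisubstituted enoate that the target needs and leave the α-stereocentre of the aldehyde intact at −78 °C.

Step 11
Reactants: 17 ethyl (2Z,4S)-2,4-dimethylhex-2-enoate
Product: 18 (2Z,4S)-2,4-dimethylhex-2-en-1-ol
Conditions: i-Bu2AlH (2.5 equiv), CH2Cl2, −78 °C; aq. potassium sodium tartrate
Reagents that add atoms: none
Why: 1,2-Reduction of an enoate with i-Bu2AlH is routine and does not touch the alkene geometry.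

Step 12
Reactants: 18 (2Z,4S)-2,4-dimethylhex-2-en-1-ol
Product: 19 (2Z,4S)-2,4-dimethylhex-2-enal
Conditions: MnO2 (15 equiv), CH2Cl2, 23 °C, dark; filtered and used at once
Reagents that add atoms: none
Why: Allylic oxidation on MnO2 is neutral and heterogeneous, which should keep the isomerisation-prone Z enal intact.

Step 13
Reactants: 19 (2Z,4S)-2,4-dimethylhex-2-enal; 20 2-(dichloromethyl)-4,4,5,5-tetramethyl-1,3,2-dioxaborolane
Product: 22 2-[(1E,3Z,5S)-3,5-dimethylhepta-1,3-dien-1-yl]-4,4,5,5-tetramethyl-1,3,2-dioxaborolane, via geminal dichromium boronate 21 (not isolated)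
Conditions: 20 (2 equiv), CrCl2 (8 equiv), LiI (4 equiv), THF, 23 °C
Reagents that add atoms: CrCl2 Cl[Cr]Cl (chromium and chloride of 21 only)
Why: The boron variant of the Takai olefination, in which divalent chromium turns the dichloride into a geminal dimetal reagent, is known to convert aldehydes and enals into E alkenylboronates and leaves the existing Z alkene as a spectator.

Step 14
Reactants: 12 diphenyl dienol phosphate of step 8; 22 (1E,3Z,5S)-dienyl pinacol boronate
Product: 23 (6R,7S,8R,8aR)-6-(TBSO)-3-[(1E,3Z,5S)-3,5-dimethylhepta-1,3-dien-1-yl]-7-methyl-7,8-bis(TESO)-6,7,8,8a-tetrahydro-1H-isochromene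
Conditions: PdCl2(dppf) (5 mol %), Cs2CO3 (3 equiv), DMF–H2O, 23 to 40 °C, dark
Reagents that add atoms: none
Why: Suzuki–Miyaura coupling of lactone-derived enol phosphates with organoboron partners is known, zerovalent palladium inserts into the C3–O(P) bond, and both alkenyl partners couple with retention of geometry.

Step 15
Reactants: 23 tris-silyl ether of step 14
Product: 24 (6R,7S,8R,8aR)-3-[(1E,3Z,5S)-3,5-dimethylhepta-1,3-dien-1-yl]-7-methyl-6,7,8,8a-tetrahydro-1H-isochromene-6,7,8-triol
Conditions: Bu4NF (6 equiv), THF, 0 to 23 °C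
Reagents that add atoms: none
Why: Fluoride cleaves all three silyl ethers in one operation under non-acidic conditions, which protects the acid-labile dienol ether and its ionisable C6 allylic alcohol.

Step 16
Reactants: 24 triol of step 15
Product: 25 (7R,8R,8aR)-3-[(1E,3Z,5S)-3,5-dimethylhepta-1,3-dien-1-yl]-7,8-dihydroxy-7-methyl-1,7,8,8a-tetrahydro-6H-isochromen-6-one
Conditions: MnO2 (20 equiv), CH2Cl2, 23 °C, dark
Reagents that add atoms: none
Why: MnO2 oxidises only the allylic C6 alcohol, because the C8 alcohol is unactivated, the C7 alcohol is tertiary, and the trans C6/C7 diol is poorly set up for glycol cleavage.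

Step 17
Reactants: 25 keto diol of step 16
Product: 26 (7R,8R,8aR)-3-[(1E,3Z,5S)-3,5-dimethylhepta-1,3-dien-1-yl]-7-hydroxy-7-methyl-6-oxo-6,7,8,8a-tetrahydro-1H-isochromen-8-yl acetate (target)
Conditions: Ac2O (1.5 equiv), pyridine, DMAP (5 mol %), CH2Cl2, 0 °C
Reagents that add atoms: acetic anhydride CC(=O)OC(C)=O
Why: Mild acetylation takes the only secondary alcohol and leaves the hindered tertiary α-ketol free, and the short cold reaction avoids vinylogous enolisation at C8a.

Compound list
1 | but-3-en-1-yl acetate | C=CCCOC(C)=O | starting material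
2 | methacrolein | C=C(C)C=O | starting material
3 | (3E)-4-methyl-5-oxopent-3-en-1-yl acetate | CC(=O)OCC/C=C(\C)C=O | intermediate
4 | (2E,4E)-5-[(tert-butyldimethylsilyl)oxy]-4-methylpenta-2,4-dien-1-yl acetate | CC(=O)OC/C=C/C(C)=C/O[Si](C)(C)C(C)(C)C | intermediate
5 | (2E,4E)-5-[(tert-butyldimethylsilyl)oxy]-4-methylpenta-2,4-dien-1-ol | OC/C=C/C(C)=C/O[Si](C)(C)C(C)(C)C | intermediate
6 | but-3-ynoic acid | C#CCC(=O)O | starting material
7 | (2E,4E)-5-[(tert-butyldimethylsilyl)oxy]-4-methylpenta-2,4-dien-1-yl but-3-ynoate | C#CCC(=O)OC/C=C/C(C)=C/O[Si](C)(C)C(C)(C)C | intermediate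
8 | (6R,8aR)-6-[(tert-butyldimethylsilyl)oxy]-7-methyl-1,4,6,8a-tetrahydro-3H-isochromen-3-one | CC1=C[C@H]2COC(=O)CC2=C[C@H]1O[Si](C)(C)C(C)(C)C | intermediate
9 | (6R,7R,8R,8aR)-6-[(tert-butyldimethylsilyl)oxy]-7,8-dihydroxy-7-methyl-1,4,6,7,8,8a-hexahydro-3H-isochromen-3-one | O=C1CC2=C[C@@H](O[Si](C)(C)C(C)(C)C)[C@](C)(O)[C@H](O)[C@H]2CO1 | intermediate
10 | (6R,7S,8R,8aR)-6-[(tert-butyldimethylsilyl)oxy]-7-methyl-7,8-bis[(triethylsilyl)oxy]-1,4,6,7,8,8a-hexahydro-3H-isochromen-3-one | O=C1CC2=C[C@@H](O[Si](C)(C)C(C)(C)C)[C@](C)(O[Si](CC)(CC)CC)[C@H](O[Si](CC)(CC)CC)[C@H]2CO1 | intermediate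
11 | potassium dienolate of 10 (C3–O−, C3=C4, C4a=C5) | [K+].[O-]C1=CC2=C[C@@H](O[Si](C)(C)C(C)(C)C)[C@](C)(O[Si](CC)(CC)CC)[C@H](O[Si](CC)(CC)CC)[C@H]2CO1 | intermediate
12 | diphenyl (6R,7S,8R,8aR)-6-[(tert-butyldimethylsilyl)oxy]-7-methyl-7,8-bis[(triethylsilyl)oxy]-6,7,8,8a-tetrahydro-1H-isochromen-3-yl phosphate | O=P(Oc1ccccc1)(Oc1ccccc1)OC1=CC2=C[C@@H](O[Si](C)(C)C(C)(C)C)[C@](C)(O[Si](CC)(CC)CC)[C@H](O[Si](CC)(CC)CC)[C@H]2CO1 | intermediate
13 | (S)-2-methylbutan-1-ol | CC[C@H](C)CO | starting material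
14 | (S)-2-methylbutanal | CC[C@H](C)C=O | intermediate
15 | ethyl 2-[bis(2,2,2-trifluoroethoxy)phosphoryl]propanoate | CCOC(=O)C(C)P(=O)(OCC(F)(F)F)OCC(F)(F)F | starting material
16 | potassium carbanion of 15 | [K+].CCOC(=O)[C-](C)P(=O)(OCC(F)(F)F)OCC(F)(F)F | intermediate
17 | ethyl (2Z,4S)-2,4-dimethylhex-2-enoate | CC[C@H](C)/C=C(C)\C(=O)OCC | intermediate
18 | (2Z,4S)-2,4-dimethylhex-2-en-1-ol | CC[C@H](C)/C=C(C)\CO | intermediate
19 | (2Z,4S)-2,4-dimethylhex-2-enal | CC[C@H](C)/C=C(C)\C=O | intermediate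
20 | 2-(dichloromethyl)-4,4,5,5-tetramethyl-1,3,2-dioxaborolane | ClC(Cl)B1OC(C)(C)C(C)(C)O1 | starting material
21 | geminal bis(dichlorochromio)methyl pinacol boronate | Cl[Cr](Cl)C([Cr](Cl)Cl)B1OC(C)(C)C(C)(C)O1 | intermediate
22 | 2-[(1E,3Z,5S)-3,5-dimethylhepta-1,3-dien-1-yl]-4,4,5,5-tetramethyl-1,3,2-dioxaborolane | CC[C@H](C)/C=C(C)\C=C\B1OC(C)(C)C(C)(C)O1 | intermediate
23 | (6R,7S,8R,8aR)-6-[(tert-butyldimethylsilyl)oxy]-3-[(1E,3Z,5S)-3,5-dimethylhepta-1,3-dien-1-yl]-7-methyl-7,8-bis[(triethylsilyl)oxy]-6,7,8,8a-tetrahydro-1H-isochromene | CC[C@H](C)/C=C(C)\C=C\C1=CC2=C[C@@H](O[Si](C)(C)C(C)(C)C)[C@](C)(O[Si](CC)(CC)CC)[C@H](O[Si](CC)(CC)CC)[C@H]2CO1 | intermediate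
24 | (6R,7S,8R,8aR)-3-[(1E,3Z,5S)-3,5-dimethylhepta-1,3-dien-1-yl]-7-methyl-6,7,8,8a-tetrahydro-1H-isochromene-6,7,8-triol | CC[C@H](C)/C=C(C)\C=C\C1=CC2=C[C@@H](O)[C@](C)(O)[C@H](O)[C@H]2CO1 | intermediate
25 | (7R,8R,8aR)-3-[(1E,3Z,5S)-3,5-dimethylhepta-1,3-dien-1-yl]-7,8-dihydroxy-7-methyl-1,7,8,8a-tetrahydro-6H-isochromen-6-one | CC[C@H](C)/C=C(C)\C=C\C1=CC2=CC(=O)[C@](C)(O)[C@H](O)[C@H]2CO1 | intermediate
26 | (7R,8R,8aR)-3-[(1E,3Z,5S)-3,5-dimethylhepta-1,3-dien-1-yl]-7-hydroxy-7-methyl-6-oxo-6,7,8,8a-tetrahydro-1H-isochromen-8-yl acetate | CC[C@H](C)/C=C(C)\C=C\C1=CC2=CC(=O)[C@](C)(O)[C@H](OC(C)=O)[C@H]2CO1 | target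

Total step count: 17.
Longest linear sequence: 12 steps (steps 1–8 and 14–17). The side-chain branch (steps 9–13) has 5 steps.

Steps most likely to fail

**Step 5.** The ester tether may stay in its extended conformation. Ring closure would then be slower than alkyne oligomerisation, alkyne-to-allene shift, ionisation of the allylic C1–O bond, or loss of silanol with aromatisation of the product.
- The fallback sets out from 7, comes back to the route at 12, and uses known reaction types only.
- A catalytic amount of Et3N in CH2Cl2 moves the triple bond of 7 into the allene and gives (2E,4E)-5-(TBSO)-4-methylpenta-2,4-dien-1-yl buta-2,3-dienoate F1.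
- Heating F1 in toluene (BHT, base-washed glass, 110–140 °C) should bring about a thermal intramolecular Diels–Alder reaction at the distal allene bond. The nucleophilic diene terminus C8a meets the electrophilic central allene carbon C4a.
- The same two bonds and both rings form, but the product is racemic and carries the conjugated C4=C4a alkene.
- Chromatography on a chiral stationary phase separates (6R,8aR)-6-(TBSO)-7-methyl-1,5,6,8a-tetrahydro-3H-isochromen-3-one F2 from its mirror image, the (6S,8aS)-lactone F3, which is set aside.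
- In F2 the only electron-rich alkene is C7=C8, so OsO4/NMO should give the (6R,7R,8R,8aR)-7,8-diol F4. Et3SiOTf/2,6-lutidine then gives the bis(triethylsilyl) ether F5.
- KN(SiMe3)2 at −78 °C takes a proton from the less hindered γ-position C5 of F5, which gives the dienolate 11, and (PhO)2P(O)Cl traps it as 12.

**Step 6.** Site selection between the two trisubstituted alkenes rests only on an electronic bias, so osmylation of C4a=C5 or double osmylation may compete.
- The fallback sets out from 5 and comes back at 9.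
- The alkyne is capped so that C4a=C5 is formed as a tetrasubstituted vinylsilane that the oxidant cannot reach.
- Jones oxidation (CrO3, H2SO4, acetone) of commercial 4-(trimethylsilyl)but-3-yn-1-ol gives 4-(trimethylsilyl)but-3-ynoic acid F6. DCC joins it to 5 to give the silyl-capped dienyl ester F7.
- The catalyst of step 5, made from whichever BINAP enantiomer leads to the 8aR series, should then give the (6S,8aR)-5-trimethylsilyl cycloadduct F8, since silyl-capped alkynes are classical partners in this cycloaddition.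
- OsO4/NMO then has only C7=C8 to attack and gives the 5-silyl diol F9.
- Ipso-protodesilylation of the vinylsilane (CF3CO2H, CH2Cl2, 0 °C) returns 9.

**Step 14.** The dienol phosphate may hydrolyse or ionise at C6 under the aqueous basic coupling conditions faster than palladium inserts. The Z alkene of the diene may also drift to E during a slow coupling.
- The fallback sets out from 19 and 10 and comes back at 23.
- The polarity is reversed and the side chain is added as a nucleophile to the lactone carbonyl.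
- Takai olefination of 19 (CHI3, CrCl2, THF) gives (1E,3Z,5S)-1-iodo-3,5-dimethylhepta-1,3-diene F10.
- t-BuLi (2 equiv, Et2O, −78 °C) turns F10 into the (1E,3Z,5S)-dienyllithium F11.
- In the presence of LaCl3·2LiCl, which curbs enolisation, F11 adds once to 10 and gives the C3 lactol F12 as a mixture of anomers.
- MsCl/Et3N dehydrates F12 towards C4 and gives 23.

Further compounds
F1 | step 5 | (2E,4E)-5-[(tert-butyldimethylsilyl)oxy]-4-methylpenta-2,4-dien-1-yl buta-2,3-dienoate | C=C=CC(=O)OC/C=C/C(C)=C/O[Si](C)(C)C(C)(C)C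
F2 | step 5 | (6R,8aR)-6-[(tert-butyldimethylsilyl)oxy]-7-methyl-1,5,6,8a-tetrahydro-3H-isochromen-3-one | CC1=C[C@H]2COC(=O)C=C2C[C@H]1O[Si](C)(C)C(C)(C)C
F3 | step 5 | (6S,8aS)-6-[(tert-butyldimethylsilyl)oxy]-7-methyl-1,5,6,8a-tetrahydro-3H-isochromen-3-one | CC1=C[C@@H]2COC(=O)C=C2C[C@@H]1O[Si](C)(C)C(C)(C)C
F4 | step 5 | (6R,7R,8R,8aR)-6-[(tert-butyldimethylsilyl)oxy]-7,8-dihydroxy-7-methyl-1,5,6,7,8,8a-hexahydro-3H-isochromen-3-one | O=C1C=C2C[C@@H](O[Si](C)(C)C(C)(C)C)[C@](C)(O)[C@H](O)[C@H]2CO1
F5 | step 5 | (6R,7S,8R,8aR)-6-[(tert-butyldimethylsilyl)oxy]-7-methyl-7,8-bis[(triethylsilyl)oxy]-1,5,6,7,8,8a-hexahydro-3H-isochromen-3-one | O=C1C=C2C[C@@H](O[Si](C)(C)C(C)(C)C)[C@](C)(O[Si](CC)(CC)CC)[C@H](O[Si](CC)(CC)CC)[C@H]2CO1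
F6 | step 6 | 4-(trimethylsilyl)but-3-ynoic acid | C[Si](C)(C)C#CCC(=O)O
F7 | step 6 | (2E,4E)-5-[(tert-butyldimethylsilyl)oxy]-4-methylpenta-2,4-dien-1-yl 4-(trimethylsilyl)but-3-ynoate | C[Si](C)(C)C#CCC(=O)OC/C=C/C(C)=C/O[Si](C)(C)C(C)(C)C
F8 | step 6 | (6S,8aR)-6-[(tert-butyldimethylsilyl)oxy]-7-methyl-5-(trimethylsilyl)-1,4,6,8a-tetrahydro-3H-isochromen-3-one | CC1=C[C@H]2COC(=O)CC2=C([Si](C)(C)C)[C@H]1O[Si](C)(C)C(C)(C)C
F9 | step 6 | (6S,7R,8R,8aR)-6-[(tert-butyldimethylsilyl)oxy]-7,8-dihydroxy-7-methyl-5-(trimethylsilyl)-1,4,6,7,8,8a-hexahydro-3H-isochromen-3-one | O=C1CC2=C([Si](C)(C)C)[C@@H](O[Si](C)(C)C(C)(C)C)[C@](C)(O)[C@H](O)[C@H]2CO1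
F10 | step 14 | (1E,3Z,5S)-1-iodo-3,5-dimethylhepta-1,3-diene | CC[C@H](C)/C=C(C)\C=C\I
F11 | step 14 | [(1E,3Z,5S)-3,5-dimethylhepta-1,3-dien-1-yl]lithium | CC[C@H](C)/C=C(C)\C=C\[Li]
F12 | step 14 | (6R,7S,8R,8aR)-6-[(tert-butyldimethylsilyl)oxy]-3-[(1E,3Z,5S)-3,5-dimethylhepta-1,3-dien-1-yl]-7-methyl-7,8-bis[(triethylsilyl)oxy]-3,4,6,7,8,8a-hexahydro-1H-isochromen-3-ol (both C3 anomers) | CC[C@H](C)/C=C(C)\C=C\C1(O)CC2=C[C@@H](O[Si](C)(C)C(C)(C)C)[C@](C)(O[Si](CC)(CC)CC)[C@H](O[Si](CC)(CC)CC)[C@H]2CO1
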